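The tetralin bond C1–C8a is traced back to a C1–C4a bond. The ring-A hydroxyl on C7 lies para to the fusion carbon C4a. Ring A can therefore be stored as a 2-methoxycyclohexadienone with C4a as spiro atom and C1–C4 completing a cyclopentane. Acid then drives a dienone–phenol 1,2-shift of the syringyl-bearing C1 from C4a to C8a. In one operation the five-membered ring becomes the six-membered one, ring A re-aromatises, its phenol appears and the target results. The spirodienone arises when a fluoride-released guaiacyl phenolate attacks a syringyl quinone methide through its para carbon. C3 and C2 come from an enantioselective C–H insertion and a lactone aldol.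

Key step: step 10

Remark on numbering: atom labels follow the tetralin numbering of the target. C1 bears the syringyl ring, C2 and C3 bear the acetoxymethyl groups, C4 is the CH2, C6 bears OMe and C7 bears OH. The target is (1S,2R,3R), that is 1,2-trans and 2,3-trans.

Remark on the catalyst (assumption): the 4R antipode of Rh2(MPPIM)4 is taken to give the (R)-lactone. If the sense of induction is the reverse, the 4S antipode is used and nothing else changes.

Remark on open centres: the carbinol carbon made in step 6 and the spiro carbon made in step 9 are carried as epimer mixtures. Both centres are erased later, so their SMILES leave them open.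

Step 1
Reactants: 1 eugenol (4-allyl-2-methoxyphenol)
Product: 2 (4-allyl-2-methoxyphenoxy)(tert-butyl)dimethylsilane
Conditions: TBSCl, imidazole, DMF, rt
Reagents that add atoms: tert-butyldimethylsilyl chloride, CC(C)(C)[Si](C)(C)Cl
Why: Imidazole-promoted silylation of a phenol installs the fluoride-labile group that serves as the trigger in step 9, and no stereocentre is involved.

Step 2
Reactants: 2 (4-allyl-2-methoxyphenoxy)(tert-butyl)dimethylsilane
Product: 4 3-[4-(tert-butyldimethylsilyloxy)-3-methoxyphenyl]propan-1-ol, via B-alkyl-9-BBN adduct 3 (not isolated)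
Conditions: 9-BBN, THF, 0 °C → rt; then NaBO3·4H2O, H2O, rt
Reagents that add atoms: 9-borabicyclo[3.3.1]nonane, B1C2CCCC1CCC2 (boron and its ring, in 3 only); sodium perborate, [Na+].[O-]OB=O (the hydroxyl oxygen)
Why: In this hydroboration–oxidation 9-BBN adds anti-Markovnikov to the terminal alkene, and the mild perborate oxidation should spare the aryl silyl ether.

Step 3
Reactants: 4 3-[4-(tert-butyldimethylsilyloxy)-3-methoxyphenyl]propan-1-ol
Product: 6 3-[4-(tert-butyldimethylsilyloxy)-3-methoxyphenyl]propyl diazoacetate, via bromoacetate 5 (not isolated)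
Conditions: BrCH2COBr, NaHCO3, MeCN, 0 °C; crude ester, then TsNHNHTs, DBU, THF, 0 °C
Reagents that add atoms: bromoacetyl bromide, O=C(Br)CBr; N,N'-ditosylhydrazine, Cc1ccc(cc1)S(=O)(=O)NNS(=O)(=O)c1ccc(C)cc1
Why: O-acylation is followed by the ditosylhydrazine route to diazoacetates, in which the bromide alkylates the hydrazine and DBU expels two sulfinates, and the short anhydrous exposure at 0 °C should leave the aryl silyl ether intact.

Step 4
Reactants: 6 3-[4-(tert-butyldimethylsilyloxy)-3-methoxyphenyl]propyl diazoacetate
Product: 7 (R)-4-[4-(tert-butyldimethylsilyloxy)-3-methoxybenzyl]dihydrofuran-2(3H)-one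
Conditions: Rh2(4R-MPPIM)4 (1 mol %), CH2Cl2, reflux, slow addition of 6
Reagents that add atoms: none
Why: In this enantioselective intramolecular rhodium-carbenoid C–H insertion with a chiral dirhodium carboxamidate, the five-membered-ring preference directs the carbenoid to the central CH2 of the propyl chain and the ligand pocket selects one of its two enantiotopic hydrogens, which sets the future C3 as R.

Step 5
Reactants: 8 syringaldehyde (4-hydroxy-3,5-dimethoxybenzaldehyde)
Product: 9 4-(tert-butyldimethylsilyloxy)-3,5-dimethoxybenzaldehyde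
Conditions: TBSCl, imidazole, DMAP (cat.), DMF, rt
Reagents that add atoms: tert-butyldimethylsilyl chloride, CC(C)(C)[Si](C)(C)Cl
Why: Phenol silylation of the flanked but acidic hydroxyl gives the second fluoride-labile trigger, and the aldehyde is not affected.

Step 6
Reactants: 7 (R)-4-[4-(tert-butyldimethylsilyloxy)-3-methoxybenzyl]dihydrofuran-2(3H)-one; 9 4-(tert-butyldimethylsilyloxy)-3,5-dimethoxybenzaldehyde
Product: 11 (3S,4R)-3-{[4-(tert-butyldimethylsilyloxy)-3,5-dimethoxyphenyl](hydroxy)methyl}-4-[4-(tert-butyldimethylsilyloxy)-3-methoxybenzyl]dihydrofuran-2(3H)-one (3,4-trans, both carbinol epimers), via lithium enolate 10 (not isolated)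
Conditions: LDA, THF, −78 °C; then 9, −78 °C; AcOH quench
Reagents that add atoms: lithium diisopropylamide, [Li+].CC(C)[N-]C(C)C (lithium, in 10 only)
Why: In this lithium-enolate aldol addition of a β-substituted butyrolactone the aldehyde approaches the face anti to the C4 benzyl group, which sets the future C2 (3,4-trans), while the uncontrolled carbinol centre is erased in step 9.

Step 7
Reactants: 11 aldol lactone
Product: 12 (2R,3R)-2-{[4-(tert-butyldimethylsilyloxy)-3,5-dimethoxyphenyl](hydroxy)methyl}-3-[4-(tert-butyldimethylsilyloxy)-3-methoxybenzyl]butane-1,4-diol (both carbinol epimers)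
Conditions: LiAlH4, THF, 0 °C; Na2SO4·10H2O quench
Reagents that add atoms: none
Why: Hydride reduction of the lactone to the 1,4-diol at 0 °C should outrun retro-aldol cleavage and spare the aryl silyl ethers, and it touches no stereocentre.

Step 8
Reactants: 12 triol
Product: 13 (2R,3R)-2-{acetoxy[4-(tert-butyldimethylsilyloxy)-3,5-dimethoxyphenyl]methyl}-3-[4-(tert-butyldimethylsilyloxy)-3-methoxybenzyl]butane-1,4-diyl diacetate (both benzylic epimers)
Conditions: Ac2O, pyridine, DMAP (cat.), CH2Cl2, 0 °C → rt
Reagents that add atoms: acetic anhydride, CC(=O)OC(C)=O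
Why: DMAP-catalysed peracetylation installs the two primary acetates of the target and at the same time turns the benzylic hydroxyl into the leaving group for quinone methide formation.

Step 9
Reactants: 13 triacetate bis-silyl ether
Product: 15 [(1S,2R,3R)-1-(4-hydroxy-3,5-dimethoxyphenyl)-7-methoxy-8-oxospiro[4.5]deca-6,9-diene-2,3-diyl]dimethanediyl diacetate (both spiro epimers), via syringyl quinone methide 14 (not isolated)
Conditions: TBAF, THF (0.005 M), −40 → 0 °C; AcOH quench
Reagents that add atoms: none
Why: Fluoride frees both phenolates, the syringyl one expels the para-benzylic acetate (1,6-elimination) to give 14, and the guaiacyl phenolate, whose only carbon within reach is the one para to O⁻, adds to it in a 5-exo-trig Ar1⁻-5 dearomatising para-alkylation (a 1,6-conjugate addition) that is reversible, so that C2 places the aryl group trans to its acetoxymethyl neighbour while high dilution suppresses intermolecular O-alkylation.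

Step 10
Reactants: 15 spirodienone
Product: 16 [(1S,2R,3R)-7-hydroxy-1-(4-hydroxy-3,5-dimethoxyphenyl)-6-methoxy-1,2,3,4-tetrahydronaphthalene-2,3-diyl]dimethanediyl diacetate (target)
Conditions: TFA, CH2Cl2, 0 °C
Reagents that add atoms: none
Why: TFA protonates the dienone oxygen of 15 to a 4-hydroxycyclohexadienyl cation whose charge lies on the two CH carbons flanking the spiro atom C4a, C1 then shifts suprafacially from C4a to the neighbouring CH (the future C8a), and loss of that proton restores aromatic ring A with its C7 hydroxyl. This is the dienone–phenol rearrangement, the classical passage from spiro[4.5]deca-1,4-dien-3-ones to 5,6,7,8-tetrahydro-2-naphthols, driven here by the aromatisation energy stored in step 9. No ring is closed from an open chain: the cyclopentane C4a–C1–C2–C3–C4 takes up C8a by the 1,2-shift and becomes the six-membered ring, and if the shift turns stepwise through the ring-opened syringyl-stabilised cation, an Ar2-6 Friedel–Crafts reclosure at the same carbon gives the same ring. C2 and C3 are not touched; C1 migrates with retention, and in the stepwise variant C2 directs the aryl group into the equatorial 1,2-trans position, so both paths should give 1S. Two selectivities are needed: C1 must migrate rather than C4H2, which its benzylic link to the electron-rich syringyl ring secures, and it must go to the CH remote from the methoxy group, which follows because the enol-ether oxygen feeds electron density into the other, more hindered terminus, so that C1 ends para to OMe. Both spiro epimers converge on 16, and the primary acetates and the free phenols should tolerate cold TFA.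

Compound list
1 | eugenol | C=CCc1ccc(O)c(OC)c1 | starting material
2 | (4-allyl-2-methoxyphenoxy)(tert-butyl)dimethylsilane | C=CCc1ccc(O[Si](C)(C)C(C)(C)C)c(OC)c1 | intermediate
3 | B-{3-[4-(tert-butyldimethylsilyloxy)-3-methoxyphenyl]propyl}-9-borabicyclo[3.3.1]nonane | COc1cc(CCCB2C3CCCC2CCC3)ccc1O[Si](C)(C)C(C)(C)C | intermediate (not isolated)
4 | 3-[4-(tert-butyldimethylsilyloxy)-3-methoxyphenyl]propan-1-ol | OCCCc1ccc(O[Si](C)(C)C(C)(C)C)c(OC)c1 | intermediate
5 | 3-[4-(tert-butyldimethylsilyloxy)-3-methoxyphenyl]propyl bromoacetate | BrCC(=O)OCCCc1ccc(O[Si](C)(C)C(C)(C)C)c(OC)c1 | intermediate (not isolated)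
6 | 3-[4-(tert-butyldimethylsilyloxy)-3-methoxyphenyl]propyl diazoacetate | [N-]=[N+]=CC(=O)OCCCc1ccc(O[Si](C)(C)C(C)(C)C)c(OC)c1 | intermediate
7 | (R)-4-[4-(tert-butyldimethylsilyloxy)-3-methoxybenzyl]dihydrofuran-2(3H)-one | O=C1C[C@@H](Cc2ccc(O[Si](C)(C)C(C)(C)C)c(OC)c2)CO1 | intermediate
8 | syringaldehyde | O=Cc1cc(OC)c(O)c(OC)c1 | starting material
9 | 4-(tert-butyldimethylsilyloxy)-3,5-dimethoxybenzaldehyde | O=Cc1cc(OC)c(O[Si](C)(C)C(C)(C)C)c(OC)c1 | intermediate
10 | lithium enolate of 7 | [Li]OC1=C[C@@H](Cc2ccc(O[Si](C)(C)C(C)(C)C)c(OC)c2)CO1 | intermediate (not isolated)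
11 | (3S,4R)-aldol lactone, carbinol centre open | OC(c1cc(OC)c(O[Si](C)(C)C(C)(C)C)c(OC)c1)[C@H]1C(=O)OC[C@@H]1Cc1ccc(O[Si](C)(C)C(C)(C)C)c(OC)c1 | intermediate
12 | (2R,3R)-triol, carbinol centre open | OC(c1cc(OC)c(O[Si](C)(C)C(C)(C)C)c(OC)c1)[C@@H](CO)[C@H](CO)Cc1ccc(O[Si](C)(C)C(C)(C)C)c(OC)c1 | intermediate
13 | (2R,3R)-triacetate bis-silyl ether, benzylic centre open | CC(=O)OC(c1cc(OC)c(O[Si](C)(C)C(C)(C)C)c(OC)c1)[C@@H](COC(C)=O)[C@H](COC(C)=O)Cc1ccc(O[Si](C)(C)C(C)(C)C)c(OC)c1 | intermediate
14 | (2R,3R)-2-[(3,5-dimethoxy-4-oxocyclohexa-2,5-dien-1-ylidene)methyl]-3-(4-hydroxy-3-methoxybenzyl)butane-1,4-diyl diacetate, present as its guaiacyl phenolate | COC1=CC(=C[C@@H](COC(C)=O)[C@H](COC(C)=O)Cc2ccc(O)c(OC)c2)C=C(OC)C1=O | intermediate (not isolated)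
15 | (1S,2R,3R)-spiro[4.5]deca-6,9-dien-8-one, spiro centre open | COC1=CC2(C=CC1=O)[C@H](c1cc(OC)c(O)c(OC)c1)[C@@H](COC(C)=O)[C@H](COC(C)=O)C2 | intermediate
16 | (1S,2R,3R)-aryltetralin diacetate CNP0265800.1 | COc1cc2c(cc1O)[C@H](c1cc(OC)c(O)c(OC)c1)[C@@H](COC(C)=O)[C@H](COC(C)=O)C2 | target

Total step count: 10. Longest linear sequence: 9 (steps 1–4 and 6–10).

Steps most likely to fail

Step 9. The quinone methide may tautomerise to the styrene with loss of the C2 centre. It may also be consumed by intermolecular trapping or oligomerisation, and fluoride may strip primary acetates. The fallback makes the quinone methide by oxidation instead of elimination; it sets out from 13 and returns at 15. Hydrogenolysis of the benzylic acetate (H2, Pd/C, EtOAc) should give (2R,3R)-2-[4-(tert-butyldimethylsilyloxy)-3,5-dimethoxybenzyl]-3-[4-(tert-butyldimethylsilyloxy)-3-methoxybenzyl]butane-1,4-diyl diacetate F1. TBAF buffered with AcOH should then free the stable bisphenol (2R,3R)-2-(4-hydroxy-3,5-dimethoxybenzyl)-3-(4-hydroxy-3-methoxybenzyl)butane-1,4-diyl diacetate F2. Ag2O in CH2Cl2 should oxidise the more electron-rich 2,6-dimethoxyphenol to the same quinone methide 14 under neutral, fluoride-free conditions. A catalytic amount of DBU at high dilution should close it to 15.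

Step 10. The free syringyl phenol may favour full ionisation, followed by oligomerisation instead of reclosure. Part of the migration may also go to the methoxy-flanked terminus. The fallback is an acylative rearrangement; it sets out from 15 and returns at 16. Ac2O with catalytic H2SO4 at 0 °C should first acetylate the syringyl hydroxyl, which damps its donor strength and keeps the shift concerted. The new phenol is then trapped irreversibly, giving the (1S,2R,3R)-tetraacetate of the aryltetralin F3. NH4OAc in aqueous MeOH at rt should cleave the two aryl acetates chemoselectively in the presence of the two alkyl acetates and give 16.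

Step 4. Discrimination of the enantiotopic hydrogens may be insufficient. Carbene dimerisation or attack on the electron-rich arene may also compete with insertion. The fallback uses an auxiliary instead of a catalyst; it sets out from 4 and returns at 7.
- TEMPO/PhI(OAc)2 in MeCN–H2O should give 3-[4-(tert-butyldimethylsilyloxy)-3-methoxyphenyl]propanoic acid F4.
- PivCl/Et3N followed by lithiated (S)-4-benzyl-2-oxazolidinone should give the N-acyl oxazolidinone F5.
- Evans asymmetric alkylation (NaHMDS, tert-butyl bromoacetate, THF, −78 °C; attack anti to the auxiliary benzyl group) should give the (R)-configured succinate imide F6.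
- LiBH4 in THF–MeOH should release tert-butyl (R)-3-(hydroxymethyl)-4-[4-(tert-butyldimethylsilyloxy)-3-methoxyphenyl]butanoate F7.
- TFA in CH2Cl2 should cleave the tert-butyl ester and close the lactone 7.

Further compounds
F1 | step 9 | (2R,3R)-2-[4-(tert-butyldimethylsilyloxy)-3,5-dimethoxybenzyl]-3-[4-(tert-butyldimethylsilyloxy)-3-methoxybenzyl]butane-1,4-diyl diacetate | COc1cc(C[C@@H](COC(C)=O)[C@H](COC(C)=O)Cc2ccc(O[Si](C)(C)C(C)(C)C)c(OC)c2)cc(OC)c1O[Si](C)(C)C(C)(C)C
F2 | step 9 | (2R,3R)-2-(4-hydroxy-3,5-dimethoxybenzyl)-3-(4-hydroxy-3-methoxybenzyl)butane-1,4-diyl diacetate | COc1cc(C[C@@H](COC(C)=O)[C@H](COC(C)=O)Cc2ccc(O)c(OC)c2)cc(OC)c1O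
F3 | step 10 | (1S,2R,3R)-tetraacetate of the aryltetralin | COc1cc2c(cc1OC(C)=O)[C@H](c1cc(OC)c(OC(C)=O)c(OC)c1)[C@@H](COC(C)=O)[C@H](COC(C)=O)C2
F4 | step 4 | 3-[4-(tert-butyldimethylsilyloxy)-3-methoxyphenyl]propanoic acid | OC(=O)CCc1ccc(O[Si](C)(C)C(C)(C)C)c(OC)c1
F5 | step 4 | (S)-4-benzyl-3-{3-[4-(tert-butyldimethylsilyloxy)-3-methoxyphenyl]propanoyl}oxazolidin-2-one | O=C(CCc1ccc(O[Si](C)(C)C(C)(C)C)c(OC)c1)N1[C@@H](Cc2ccccc2)COC1=O
F6 | step 4 | tert-butyl (R)-4-[(S)-4-benzyl-2-oxooxazolidin-3-yl]-3-[4-(tert-butyldimethylsilyloxy)-3-methoxybenzyl]-4-oxobutanoate | O=C([C@@H](CC(=O)OC(C)(C)C)Cc1ccc(O[Si](C)(C)C(C)(C)C)c(OC)c1)N1[C@@H](Cc2ccccc2)COC1=O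
F7 | step 4 | tert-butyl (R)-3-(hydroxymethyl)-4-[4-(tert-butyldimethylsilyloxy)-3-methoxyphenyl]butanoate | OC[C@@H](CC(=O)OC(C)(C)C)Cc1ccc(O[Si](C)(C)C(C)(C)C)c(OC)c1
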